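**Strategy.** Everything rests on closing the pyran ring last, by joining the C4 methylene to C4a of ring A. The precursor is an open-chain (S)-aryl ether: the 3,5-dimethoxy-4-prenylphenyl ether of 3-iodo-1-(4-methoxyphenyl)propan-1-ol, its C2 stereocentre set by CBS reduction and Mitsunobu inversion. A Pd(PPh3)4-catalysed radical C–H alkylation converts the primary iodide into a C4 radical that attacks ring A ortho to O1 and delivers the chroman directly at the final oxidation level. The step exploits ring A itself: its two carbons ortho to O1 are equivalent by local symmetry, so one regioisomer is possible, and the oxygens on C5, C7 and C8a stabilise the cyclohexadienyl intermediate.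

Key step: step 6

Remark: the target SMILES corresponds to the (2S)-flavan; flavan numbering (O1, C2, C3, C4, C4a, C5 to C8, C8a) is used throughout.
Remark: 1,3-dimethoxybenzene, prenyl bromide and 3-chloro-1-(4-methoxyphenyl)propan-1-one are taken as articles of commerce.

Step 1
Reactants: 1 1,3-dimethoxybenzene; 2 prenyl bromide (1-bromo-3-methylbut-2-ene)
Product: 4 1,3-dimethoxy-2-(3-methylbut-2-en-1-yl)benzene, via (2,6-dimethoxyphenyl)lithium 3 (not isolated)
Conditions: n-BuLi, THF, 0 °C to rt; then CuI (10 mol %), 2, −78 °C to rt
Reagents that add atoms: none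
Why: Directed ortho-metalation, in which both methoxy groups steer n-BuLi to C2 of 1, followed by copper-assisted SN2 displacement of bromide at the primary carbon of 2.

Step 2
Reactants: 4 1,3-dimethoxy-2-(3-methylbut-2-en-1-yl)benzene
Product: 6 3,5-dimethoxy-4-(3-methylbut-2-en-1-yl)phenol, via aryl pinacol boronate 5 (not isolated)
Conditions: [Ir(OMe)(cod)]2 (1.5 mol %), dtbpy (3 mol %), B2pin2, THF, 80 °C; then aq. H2O2, NaOH, 0 °C to rt
Reagents that add atoms: bis(pinacolato)diboron, CC1(C)OB(OC1(C)C)B1OC(C)(C)C(C)(C)O1 (boryl group of intermediate 5 only); hydrogen peroxide, OO (phenol oxygen of 6)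
Why: Sterically controlled iridium-catalysed aromatic C–H borylation should pick C5 of 4, the only ring C–H without an ortho substituent, and alkaline peroxide then oxidises the C–B bond at the ipso carbon without epoxidising the isolated trisubstituted olefin.

Step 3
Reactants: 7 3-chloro-1-(4-methoxyphenyl)propan-1-one
Product: 8 (R)-3-chloro-1-(4-methoxyphenyl)propan-1-ol
Conditions: (S)-Me-CBS oxazaborolidine (10 mol %), BH3·SMe2, THF, 0 °C; MeOH, then aqueous work-up
Reagents that add atoms: none
Why: Corey–Bakshi–Shibata reduction, in which the aryl group acts as the large and the chloroethyl group as the small substituent, so the (S)-oxazaborolidine–borane complex delivers hydride to the Si face and sets the (R)-carbinol centre.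

Step 4
Reactants: 6 3,5-dimethoxy-4-(3-methylbut-2-en-1-yl)phenol; 8 (R)-3-chloro-1-(4-methoxyphenyl)propan-1-ol
Product: 9 (S)-5-[3-chloro-1-(4-methoxyphenyl)propoxy]-1,3-dimethoxy-2-(3-methylbut-2-en-1-yl)benzene
Conditions: PPh3, DIAD, toluene, 0 °C to rt
Reagents that add atoms: none
Why: Mitsunobu etherification, in which the phenoxide of 6 displaces the oxyphosphonium of 8 by SN2 with inversion, turning the (R)-carbinol into the (S)-ether carbon that becomes C2, while the primary chloride is left untouched.

Step 5
Reactants: 9 (S)-5-[3-chloro-1-(4-methoxyphenyl)propoxy]-1,3-dimethoxy-2-(3-methylbut-2-en-1-yl)benzene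
Product: 10 (S)-5-[3-iodo-1-(4-methoxyphenyl)propoxy]-1,3-dimethoxy-2-(3-methylbut-2-en-1-yl)benzene
Conditions: NaI, acetone, reflux
Reagents that add atoms: sodium iodide, [Na+].[I-]
Why: Finkelstein halide exchange (SN2 at the primary carbon, driven by precipitation of NaCl) gives the iodide needed for the key step and does not touch the remote stereocentre.

Step 6
Reactants: 10 (S)-5-[3-iodo-1-(4-methoxyphenyl)propoxy]-1,3-dimethoxy-2-(3-methylbut-2-en-1-yl)benzene
Product: 11 (2S)-5,7-dimethoxy-2-(4-methoxyphenyl)-6-(3-methylbut-2-en-1-yl)chromane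
Conditions: Pd(PPh3)4 (10 mol %), K3PO4, 1,4-dioxane, 100 °C
Reagents that add atoms: none
Why: Zerovalent palladium abstracts the iodine atom of the primary iodide to give a C4 alkyl radical and a monovalent palladium iodide; the radical adds to the ring A carbon ortho to O1 (the future C4a), and the cyclohexadienyl radical, whose spin sits on the three oxygen-bearing carbons C5, C7 and C8a, is oxidised by the palladium iodide and deprotonated by K3PO4, which restores the arene and the zerovalent catalyst. The closest known reaction type is the palladium-catalysed ring-forming aromatic C–H alkylation with unactivated alkyl halides, a catalytic homolytic aromatic substitution. The pyran ring closes as a six-membered ring by ortho attack of the tethered radical (formally 6-exo-trig onto the C4a=C5 bond). No stereocentre is formed; C2, set in steps 3 and 4, is not part of the radical and meets neither acid nor strong base, so it should be retained. The step needs regioselectivity on ring A and chemoselectivity against the anisyl ring and the prenyl olefin: the two positions ortho to O1 are equivalent by the local twofold symmetry of the 3,5-dimethoxy-4-prenylphenoxy unit, attack on the anisyl ring would require a strained five-membered closure, and the olefin lies out of reach of the tether.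

**Compound list**

1 | 1,3-dimethoxybenzene | COc1cccc(OC)c1 | starting material
2 | prenyl bromide (1-bromo-3-methylbut-2-ene) | CC(C)=CCBr | starting material
3 | (2,6-dimethoxyphenyl)lithium | [Li]c1c(OC)cccc1OC | intermediate
4 | 1,3-dimethoxy-2-(3-methylbut-2-en-1-yl)benzene | COc1cccc(OC)c1CC=C(C)C | intermediate
5 | 2-[3,5-dimethoxy-4-(3-methylbut-2-en-1-yl)phenyl]-4,4,5,5-tetramethyl-1,3,2-dioxaborolane | COc1cc(B2OC(C)(C)C(C)(C)O2)cc(OC)c1CC=C(C)C | intermediate
6 | 3,5-dimethoxy-4-(3-methylbut-2-en-1-yl)phenol | COc1cc(O)cc(OC)c1CC=C(C)C | intermediate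
7 | 3-chloro-1-(4-methoxyphenyl)propan-1-one | COc1ccc(C(=O)CCCl)cc1 | starting material
8 | (R)-3-chloro-1-(4-methoxyphenyl)propan-1-ol | COc1ccc([C@@H](CCCl)O)cc1 | intermediate
9 | (S)-5-[3-chloro-1-(4-methoxyphenyl)propoxy]-1,3-dimethoxy-2-(3-methylbut-2-en-1-yl)benzene | COc1ccc([C@H](CCCl)Oc2cc(OC)c(CC=C(C)C)c(OC)c2)cc1 | intermediate
10 | (S)-5-[3-iodo-1-(4-methoxyphenyl)propoxy]-1,3-dimethoxy-2-(3-methylbut-2-en-1-yl)benzene | COc1ccc([C@H](CCI)Oc2cc(OC)c(CC=C(C)C)c(OC)c2)cc1 | intermediate
11 | (2S)-5,7-dimethoxy-2-(4-methoxyphenyl)-6-(3-methylbut-2-en-1-yl)chromane | COc1ccc([C@@H]2CCc3c(cc(OC)c(CC=C(C)C)c3OC)O2)cc1 | target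

**Count**

Total step count: 6. Longest linear sequence: 5 steps (steps 1, 2, 4, 5, 6); the second branch (steps 3, 4, 5, 6) joins at step 4.

**Steps most likely to fail**

Step 6 (key step). The tethered primary radical may add too slowly to the electron-rich ring, so that β-hydride elimination to the allyl ether or simple reduction of the C–I bond overtakes ring closure. The fallback forms the same bond by a polar, two-electron closure and sets out from chloride 9. NIS (1.0 equiv) in MeCN at 0 °C should iodinate ring A at one of its two equivalent free positions, which are by far the most nucleophilic aromatic carbons in the molecule, to give (S)-1-[3-chloro-1-(4-methoxyphenyl)propoxy]-2-iodo-3,5-dimethoxy-4-(3-methylbut-2-en-1-yl)benzene F1. Iodine–lithium exchange with t-BuLi (2 equiv) in THF at −100 °C should give the ortho-lithiated aryl ether F2 (not isolated). On warming to rt this should displace the primary chloride in a Parham cyclisation (6-exo-tet) and come back to the route at target 11.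

Step 4. The p-methoxybenzylic oxyphosphonium intermediate may ionise, so that an SN1 pathway erodes the enantiomeric purity or elimination competes with substitution. The fallback sets the C2–O stereocentre by catalyst control and sets out from phenol 6. Methyl (E)-3-(4-methoxyphenyl)allyl carbonate F3 would be made from commercial 4-methoxycinnamyl alcohol (ClCO2Me, pyridine). The lithium phenoxide of 6, [Ir(cod)Cl]2 and a BINOL-derived phosphoramidite ligand bearing a bis(1-phenylethyl)amine unit (the ligand enantiomer that delivers the S product), in THF at 50 °C, should give the branched ether (S)-1,3-dimethoxy-5-[1-(4-methoxyphenyl)allyloxy]-2-(3-methylbut-2-en-1-yl)benzene F4 by enantioselective allylic etherification. 9-BBN in THF should hydroborate only the monosubstituted vinyl group to the B-alkyl-9-borabicyclononane adduct F5 (not isolated), and NaBO3·4H2O should oxidise it to (S)-3-[3,5-dimethoxy-4-(3-methylbut-2-en-1-yl)phenoxy]-3-(4-methoxyphenyl)propan-1-ol F6. I2, PPh3 and imidazole in CH2Cl2 would then give iodide 10, where the fallback comes back to the route.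

Step 2. The prenyl olefin may be hydroborated or borylated at its vinylic C–H under the iridium conditions, or be attacked during the oxidation. The fallback reverses the order of oxygenation and prenylation and sets out from 1. The same borylation and peroxide oxidation on 1, which carries no olefin, should give 2-(3,5-dimethoxyphenyl)-4,4,5,5-tetramethyl-1,3,2-dioxaborolane F7 (not isolated) and then 3,5-dimethoxyphenol F8. TIPSCl and imidazole in DMF should give (3,5-dimethoxyphenoxy)triisopropylsilane F9. n-BuLi in THF at 0 °C should lithiate between the two methoxy groups, the bulky silyl ether being a poor director, to give [2,6-dimethoxy-4-(triisopropylsilyloxy)phenyl]lithium F10 (not isolated). CuI and prenyl bromide 2 should then give [3,5-dimethoxy-4-(3-methylbut-2-en-1-yl)phenoxy]triisopropylsilane F11, and TBAF in THF would release phenol 6, where the fallback comes back to the route.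

**Further compounds**

F1 | step 6 | (S)-1-[3-chloro-1-(4-methoxyphenyl)propoxy]-2-iodo-3,5-dimethoxy-4-(3-methylbut-2-en-1-yl)benzene | COc1ccc([C@H](CCCl)Oc2cc(OC)c(CC=C(C)C)c(OC)c2I)cc1
F2 | step 6 | ortho-lithiated aryl ether from F1 | COc1ccc([C@H](CCCl)Oc2cc(OC)c(CC=C(C)C)c(OC)c2[Li])cc1
F3 | step 4 | methyl (E)-3-(4-methoxyphenyl)allyl carbonate | COC(=O)OC/C=C/c1ccc(OC)cc1
F4 | step 4 | (S)-1,3-dimethoxy-5-[1-(4-methoxyphenyl)allyloxy]-2-(3-methylbut-2-en-1-yl)benzene | COc1ccc([C@H](C=C)Oc2cc(OC)c(CC=C(C)C)c(OC)c2)cc1
F5 | step 4 | B-alkyl-9-borabicyclononane adduct of F4 | COc1ccc([C@H](CCB2C3CCCC2CCC3)Oc2cc(OC)c(CC=C(C)C)c(OC)c2)cc1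
F6 | step 4 | (S)-3-[3,5-dimethoxy-4-(3-methylbut-2-en-1-yl)phenoxy]-3-(4-methoxyphenyl)propan-1-ol | COc1ccc([C@H](CCO)Oc2cc(OC)c(CC=C(C)C)c(OC)c2)cc1
F7 | step 2 | 2-(3,5-dimethoxyphenyl)-4,4,5,5-tetramethyl-1,3,2-dioxaborolane | COc1cc(OC)cc(B2OC(C)(C)C(C)(C)O2)c1
F8 | step 2 | 3,5-dimethoxyphenol | COc1cc(O)cc(OC)c1
F9 | step 2 | (3,5-dimethoxyphenoxy)triisopropylsilane | COc1cc(OC)cc(O[Si](C(C)C)(C(C)C)C(C)C)c1
F10 | step 2 | [2,6-dimethoxy-4-(triisopropylsilyloxy)phenyl]lithium | [Li]c1c(OC)cc(O[Si](C(C)C)(C(C)C)C(C)C)cc1OC
F11 | step 2 | [3,5-dimethoxy-4-(3-methylbut-2-en-1-yl)phenoxy]triisopropylsilane | COc1cc(O[Si](C(C)C)(C(C)C)C(C)C)cc(OC)c1CC=C(C)C
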